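**Assumption:** the SMILES is taken literally. The two halves then derive from opposite enantiomers of 4-isopropylcyclohex-2-enone (cryptone), so both are made. Locants below use 2-benzoxepine numbering for the lactone half (C1 lactone C=O, O2, C3, C4, C5, C5a, C6, C7, C8, C9, C9a) and primed cyclohexene numbering for the acyl half.

**Retrosynthetic overview**
1. Last bond: the ester C–O between the halves, made by opening a spiro-epoxide on the lactone half with the right-hand acrylic acid; one acidolysis then frees CO2H and CH2OH.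
2. Ring B (seven-membered ene-lactone) is closed by ring-closing metathesis of a vinyl group with a 2-(acyloxymethyl)acrylate, after ring A exists.
3. Key new step: one-pot enolate carboxylation / carboxylate-shielded sulfur-ylide epoxidation / O-alkylation sets C9a and C9 and brings in the lactone carbon.
4. Right-hand acid: enol triflate, ozonolysis, oxa-Michael/Horner–Wadsworth–Emmons olefination, Stille hydroxymethylation.
5. Ring order: rings A and C (six-membered carbocycles) first, from (R)- and (S)-cryptone by organocatalytic Michael/aldol annulation with trans vinyl conjugate addition; ring B last.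

**Lactone half (steps 1–4)**

Step 1
Reactants: 1 3-methylbutanal; 2 but-3-en-2-one
Product: 4 (4R)-4-(propan-2-yl)cyclohex-2-en-1-one, via (2R)-keto aldehyde 3 (not isolated)
Conditions: (R)-2-[methoxy(diphenyl)methyl]pyrrolidine (5 mol %), ethyl 3,4-dihydroxybenzoate (20 mol %), neat, 4 °C; then LiOH (0.1 equiv), 2-propanol, rt
Reagents that add atoms: none
Why: Enamine-catalysed Michael addition, in which the enone adds to the enamine face opposite the CPh2OMe group and so sets the isopropyl-bearing carbon as R, followed by intramolecular aldol condensation (Robinson-type annulation) under base mild enough to keep the α-stereocentre.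

Step 2
Reactants: 4 (4R)-4-(propan-2-yl)cyclohex-2-en-1-one
Product: 6 {[(3R,4R)-3-ethenyl-4-(propan-2-yl)cyclohex-1-en-1-yl]oxy}trimethylsilane, via bromomagnesium enolate 5 (not isolated)
Conditions: CH2=CHMgBr, CuBr·SMe2 (10 mol %), Me3SiCl, THF, −78 °C; Et3N quench
Reagents that add atoms: vinylmagnesium bromide (C=C[Mg]Br); chlorotrimethylsilane (C[Si](C)(C)Cl)
Why: Copper-catalysed, Me3SiCl-accelerated conjugate addition of the vinyl Grignard reagent anti to the C4 isopropyl group sets the trans C5a stereocentre, and in situ O-silylation stores the enolate regiochemistry.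

Step 3
Reactants: 6 {[(3R,4R)-3-ethenyl-4-(propan-2-yl)cyclohex-1-en-1-yl]oxy}trimethylsilane; 7 tert-butyl 2-(bromomethyl)prop-2-enoate
Product: 11 2-(tert-butoxycarbonyl)prop-2-en-1-yl (3S,4S,5R,6R)-5-ethenyl-6-(propan-2-yl)-1-oxaspiro[2.5]octane-4-carboxylate, via lithium enolate 8 (not isolated), via lithium keto carboxylate 9 (not isolated), via lithium epoxy carboxylate 10 (not isolated)
Conditions: MeLi, THF, 0 °C; CO2, −78 °C, then argon purge; Me2S=CH2 (from Me3S+ I−, n-BuLi, THF, −10 °C), −78 → −20 °C; then 7, DMF, 0 °C → rt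
Reagents that add atoms: carbon dioxide (O=C=O); trimethylsulfonium iodide (C[S+](C)C.[I-])
Why: Proposed new method: carboxylate-shielded Corey–Chaykovsky epoxidation within a one-pot enolate carboxylation/methylenation/O-alkylation — MeLi releases the regiodefined lithium enolate 8, CO2 adds at the enolate carbon anti to the neighbouring vinyl group (trans C9a–C1 bond), and in the lithium β-keto carboxylate 9 the remaining α-proton could only be removed by forming a dianion (estimated pKa well above the roughly 18 of Me3S+), so the non-stabilised ylide adds to the Li-chelated ketone instead of deprotonating it, irreversibly and from the axial face as with 2-alkylcyclohexanones, giving after loss of Me2S the epoxide with axial CH2 and equatorial O (the C9 stereocentre), while the carboxylate, which can reach the epoxide CH2 only by a disfavoured 5-endo opening, is O-alkylated by allylic bromide 7; closest known reactions are Corey–Chaykovsky epoxidation of simple cyclohexanones, CO2 trapping of lithium enolates and carboxylate alkylation with 2-(bromomethyl)acrylates, whereas sulfur ylides are known only to deprotonate β-keto esters.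

Step 4
Reactants: 11 2-(tert-butoxycarbonyl)prop-2-en-1-yl (3S,4S,5R,6R)-5-ethenyl-6-(propan-2-yl)-1-oxaspiro[2.5]octane-4-carboxylate
Product: 12 tert-butyl (5aS,6R,9S,9aS)-1-oxo-6-(propan-2-yl)-1,3,5a,6,7,8-hexahydro-9aH-spiro[2-benzoxepine-9,2'-oxirane]-4-carboxylate
Conditions: second-generation Hoveyda–Grubbs catalyst RuCl2(=CH-C6H4-2-OCHMe2)(H2IMes) (5 mol %), toluene (5 mM), 80 °C
Reagents that add atoms: none
Why: Ring-closing metathesis between the vinyl group and the 1,1-disubstituted acrylate closes the trans-fused seven-membered ring B with the C4=C5 bond necessarily cis in the ring; the epoxide and both esters are inert to the ruthenium carbene and no stereocentre is touched.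

**Acyl half (steps 5–10)**

Step 5
Reactants: 1 3-methylbutanal; 2 but-3-en-2-one
Product: 14 (4S)-4-(propan-2-yl)cyclohex-2-en-1-one, via (2S)-keto aldehyde 13 (not isolated)
Conditions: (S)-2-[methoxy(diphenyl)methyl]pyrrolidine (5 mol %), ethyl 3,4-dihydroxybenzoate (20 mol %), neat, 4 °C; then LiOH (0.1 equiv), 2-propanol, rt
Reagents that add atoms: none
Why: Same enamine Michael addition/aldol condensation as step 1 with the enantiomeric catalyst, which sets the isopropyl-bearing carbon as S.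

Step 6
Reactants: 14 (4S)-4-(propan-2-yl)cyclohex-2-en-1-one
Product: 16 (3S,4S)-3-ethenyl-4-(propan-2-yl)cyclohex-1-en-1-yl trifluoromethanesulfonate, via bromomagnesium enolate 15 (not isolated)
Conditions: CH2=CHMgBr, CuBr·SMe2 (10 mol %), THF, −78 → −40 °C; then N-(5-chloropyridin-2-yl)bis(trifluoromethanesulfonimide), −78 °C → rt
Reagents that add atoms: vinylmagnesium bromide (C=C[Mg]Br); N-(5-chloropyridin-2-yl)bis(trifluoromethanesulfonimide), Comins' reagent (FC(F)(F)S(=O)(=O)N(c1ccc(Cl)cn1)S(=O)(=O)C(F)(F)F)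
Why: Copper-catalysed conjugate addition anti to the isopropyl group sets the trans C1' stereocentre, and O-triflation of the regiodefined enolate fixes the ring double bond between C2' and C3'.

Step 7
Reactants: 16 (3S,4S)-3-ethenyl-4-(propan-2-yl)cyclohex-1-en-1-yl trifluoromethanesulfonate
Product: 18 (3S,4S)-3-formyl-4-(propan-2-yl)cyclohex-1-en-1-yl trifluoromethanesulfonate, via ozonide 17 (not isolated)
Conditions: O3, CH2Cl2, −78 °C (dye end point); PPh3, −78 °C → rt; used crude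
Reagents that add atoms: ozone ([O-][O+]=O)
Why: Ozonolysis with reductive work-up cleaves only the electron-rich monosubstituted vinyl group, because the enol triflate C=C is strongly deactivated toward ozone, and the neutral work-up keeps the α-stereocentre of the β,γ-unsaturated aldehyde.

Step 8
Reactants: 18 (3S,4S)-3-formyl-4-(propan-2-yl)cyclohex-1-en-1-yl trifluoromethanesulfonate; 19 methyl 2-(dimethoxyphosphoryl)prop-2-enoate; 20 (4-methoxyphenyl)methanol
Product: 23 methyl (2E)-2-{[(4-methoxyphenyl)methoxy]methyl}-3-[(1R,6S)-6-(propan-2-yl)-3-{[(trifluoromethyl)sulfonyl]oxy}cyclohex-2-en-1-yl]prop-2-enoate, via sodium alkoxide 21 (not isolated), via phosphonate carbanion 22 (not isolated)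
Conditions: 20, NaH, THF, 0 °C; 19, −78 → 0 °C; then 18, −78 → 0 °C
Reagents that add atoms: none
Why: Tandem oxa-Michael addition/Horner–Wadsworth–Emmons olefination — the alkoxide adds to the phosphonoacrylate and the resulting stabilised carbanion olefinates the α-branched aldehyde at low temperature (fast addition, little enolisation), giving mainly the E alkene with the ring trans to CO2Me; the minor Z isomer is removed by chromatography.

Step 9
Reactants: 23 methyl (2E)-2-{[(4-methoxyphenyl)methoxy]methyl}-3-[(1R,6S)-6-(propan-2-yl)-3-{[(trifluoromethyl)sulfonyl]oxy}cyclohex-2-en-1-yl]prop-2-enoate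
Product: 24 methyl (2E)-3-[(1S,6S)-3-(hydroxymethyl)-6-(propan-2-yl)cyclohex-2-en-1-yl]-2-{[(4-methoxyphenyl)methoxy]methyl}prop-2-enoate
Conditions: Bu3SnCH2OH, Pd(PPh3)4 (10 mol %), LiCl, 1,4-dioxane, 95 °C
Reagents that add atoms: (tributylstannyl)methanol (CCCC[Sn](CO)(CCCC)CCCC)
Why: Stille coupling of the enol triflate (oxidative addition to zerovalent palladium, LiCl-assisted transmetalation of the hydroxymethyl group) installs the ring CH2OH with the double bond position retained; the ester and ether are inert and no stereocentre is involved.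

Step 10
Reactants: 24 methyl (2E)-3-[(1S,6S)-3-(hydroxymethyl)-6-(propan-2-yl)cyclohex-2-en-1-yl]-2-{[(4-methoxyphenyl)methoxy]methyl}prop-2-enoate
Product: 26 (2E)-3-[(1S,6S)-3-(hydroxymethyl)-6-(propan-2-yl)cyclohex-2-en-1-yl]-2-{[(4-methoxyphenyl)methoxy]methyl}prop-2-enoic acid, via lithium carboxylate 25 (not isolated)
Conditions: LiOH·H2O, THF/MeOH/H2O (3:1:1), rt; then aq. HCl to pH 3
Reagents that add atoms: lithium hydroxide ([Li+].[OH-])
Why: Saponification of the only ester at room temperature leaves the benzyl-type ether, the alkene geometry and the C1' stereocentre intact.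

**Union and deprotection (steps 11–12)**

Step 11
Reactants: 12 tert-butyl (5aS,6R,9S,9aS)-1-oxo-6-(propan-2-yl)-1,3,5a,6,7,8-hexahydro-9aH-spiro[2-benzoxepine-9,2'-oxirane]-4-carboxylate; 26 (2E)-3-[(1S,6S)-3-(hydroxymethyl)-6-(propan-2-yl)cyclohex-2-en-1-yl]-2-{[(4-methoxyphenyl)methoxy]methyl}prop-2-enoic acid
Product: 27 tert-butyl (5aS,6R,9S,9aS)-9-hydroxy-9-[({(2E)-3-[(1S,6S)-3-(hydroxymethyl)-6-(propan-2-yl)cyclohex-2-en-1-yl]-2-{[(4-methoxyphenyl)methoxy]methyl}prop-2-enoyl}oxy)methyl]-1-oxo-6-(propan-2-yl)-1,3,5a,6,7,8,9,9a-octahydro-2-benzoxepine-4-carboxylate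
Conditions: 26 (1.2 equiv), Cs2CO3 (0.2 equiv), DMF, 60 °C
Reagents that add atoms: none
Why: Base-catalysed epoxide opening by the carboxylate (SN2 at the CH2 terminus of the 2,2-disubstituted oxirane, the alkoxide being reprotonated by more acid) forms the ester link directly, never frees the primary alcohol that could translactonise onto C1, and leaves the C9–O bond and hence the C9 configuration untouched.

Step 12
Reactants: 27 tert-butyl (5aS,6R,9S,9aS)-9-hydroxy-9-[({(2E)-3-[(1S,6S)-3-(hydroxymethyl)-6-(propan-2-yl)cyclohex-2-en-1-yl]-2-{[(4-methoxyphenyl)methoxy]methyl}prop-2-enoyl}oxy)methyl]-1-oxo-6-(propan-2-yl)-1,3,5a,6,7,8,9,9a-octahydro-2-benzoxepine-4-carboxylate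
Product: 28 (5aS,6R,9S,9aS)-9-hydroxy-9-[({(2E)-2-(hydroxymethyl)-3-[(1S,6S)-3-(hydroxymethyl)-6-(propan-2-yl)cyclohex-2-en-1-yl]prop-2-enoyl}oxy)methyl]-1-oxo-6-(propan-2-yl)-1,3,5a,6,7,8,9,9a-octahydro-2-benzoxepine-4-carboxylic acid
Conditions: CF3CO2H/CH2Cl2 (1:4), anisole (10 equiv), 0 °C → rt; MeOH co-evaporation
Reagents that add atoms: none
Why: Acidolysis cleaves the tert-butyl ester (loss of isobutene) and the 4-methoxybenzyl ether (cation trapped by anisole), while the lactone, the linking ester and the tertiary alcohol (flanked by two electron-withdrawing groups, so hard to ionise) persist; no stereocentre is affected.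

**Compound list**

1 | 3-methylbutanal | CC(C)CC=O | starting material
2 | but-3-en-2-one | CC(=O)C=C | starting material
3 | (2R)-5-oxo-2-(propan-2-yl)hexanal | CC(C)[C@H](C=O)CCC(C)=O | intermediate
4 | (4R)-4-(propan-2-yl)cyclohex-2-en-1-one | CC(C)[C@H]1CCC(=O)C=C1 | intermediate
5 | bromo{[(3R,4R)-3-ethenyl-4-(propan-2-yl)cyclohex-1-en-1-yl]oxy}magnesium | CC(C)[C@H]1CCC(O[Mg]Br)=C[C@@H]1C=C | intermediate
6 | {[(3R,4R)-3-ethenyl-4-(propan-2-yl)cyclohex-1-en-1-yl]oxy}trimethylsilane | CC(C)[C@H]1CCC(O[Si](C)(C)C)=C[C@@H]1C=C | intermediate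
7 | tert-butyl 2-(bromomethyl)prop-2-enoate | C=C(CBr)C(=O)OC(C)(C)C | starting material
8 | lithium (3R,4R)-3-ethenyl-4-(propan-2-yl)cyclohex-1-en-1-olate | CC(C)[C@H]1CCC([O-])=C[C@@H]1C=C.[Li+] | intermediate
9 | lithium (1S,2R,3R)-2-ethenyl-6-oxo-3-(propan-2-yl)cyclohexane-1-carboxylate | CC(C)[C@H]1CCC(=O)[C@@H](C(=O)[O-])[C@@H]1C=C.[Li+] | intermediate
10 | lithium (3S,4S,5R,6R)-5-ethenyl-6-(propan-2-yl)-1-oxaspiro[2.5]octane-4-carboxylate | CC(C)[C@H]1CC[C@@]2(CO2)[C@@H](C(=O)[O-])[C@@H]1C=C.[Li+] | intermediate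
11 | 2-(tert-butoxycarbonyl)prop-2-en-1-yl (3S,4S,5R,6R)-5-ethenyl-6-(propan-2-yl)-1-oxaspiro[2.5]octane-4-carboxylate | CC(C)[C@H]1CC[C@@]2(CO2)[C@@H](C(=O)OCC(=C)C(=O)OC(C)(C)C)[C@@H]1C=C | intermediate
12 | tert-butyl (5aS,6R,9S,9aS)-1-oxo-6-(propan-2-yl)-1,3,5a,6,7,8-hexahydro-9aH-spiro[2-benzoxepine-9,2'-oxirane]-4-carboxylate | CC(C)[C@H]1CC[C@@]2(CO2)[C@H]3C(=O)OCC(C(=O)OC(C)(C)C)=C[C@H]13 | intermediate
13 | (2S)-5-oxo-2-(propan-2-yl)hexanal | CC(C)[C@@H](C=O)CCC(C)=O | intermediate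
14 | (4S)-4-(propan-2-yl)cyclohex-2-en-1-one | CC(C)[C@@H]1CCC(=O)C=C1 | intermediate
15 | bromo{[(3S,4S)-3-ethenyl-4-(propan-2-yl)cyclohex-1-en-1-yl]oxy}magnesium | C=C[C@@H]1C=C(O[Mg]Br)CC[C@H]1C(C)C | intermediate
16 | (3S,4S)-3-ethenyl-4-(propan-2-yl)cyclohex-1-en-1-yl trifluoromethanesulfonate | C=C[C@@H]1C=C(OS(=O)(=O)C(F)(F)F)CC[C@H]1C(C)C | intermediate
17 | (3S,4S)-4-(propan-2-yl)-3-(1,2,4-trioxolan-3-yl)cyclohex-1-en-1-yl trifluoromethanesulfonate | O1OCOC1[C@@H]2C=C(OS(=O)(=O)C(F)(F)F)CC[C@H]2C(C)C | intermediate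
18 | (3S,4S)-3-formyl-4-(propan-2-yl)cyclohex-1-en-1-yl trifluoromethanesulfonate | O=C[C@@H]1C=C(OS(=O)(=O)C(F)(F)F)CC[C@H]1C(C)C | intermediate
19 | methyl 2-(dimethoxyphosphoryl)prop-2-enoate | COC(=O)C(=C)P(=O)(OC)OC | starting material
20 | (4-methoxyphenyl)methanol | COc1ccc(CO)cc1 | starting material
21 | sodium (4-methoxyphenyl)methanolate | [Na+].[O-]Cc1ccc(OC)cc1 | intermediate
22 | sodium 1-(dimethoxyphosphoryl)-1-(methoxycarbonyl)-2-[(4-methoxyphenyl)methoxy]ethan-1-ide | [Na+].COC(=O)[C-](COCc1ccc(OC)cc1)P(=O)(OC)OC | intermediate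
23 | methyl (2E)-2-{[(4-methoxyphenyl)methoxy]methyl}-3-[(1R,6S)-6-(propan-2-yl)-3-{[(trifluoromethyl)sulfonyl]oxy}cyclohex-2-en-1-yl]prop-2-enoate | COC(=O)/C(=C/[C@@H]1C=C(OS(=O)(=O)C(F)(F)F)CC[C@H]1C(C)C)COCc2ccc(OC)cc2 | intermediate
24 | methyl (2E)-3-[(1S,6S)-3-(hydroxymethyl)-6-(propan-2-yl)cyclohex-2-en-1-yl]-2-{[(4-methoxyphenyl)methoxy]methyl}prop-2-enoate | COC(=O)/C(=C/[C@@H]1C=C(CO)CC[C@H]1C(C)C)COCc2ccc(OC)cc2 | intermediate
25 | lithium (2E)-3-[(1S,6S)-3-(hydroxymethyl)-6-(propan-2-yl)cyclohex-2-en-1-yl]-2-{[(4-methoxyphenyl)methoxy]methyl}prop-2-enoate | [Li+].[O-]C(=O)/C(=C/[C@@H]1C=C(CO)CC[C@H]1C(C)C)COCc2ccc(OC)cc2 | intermediate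
26 | (2E)-3-[(1S,6S)-3-(hydroxymethyl)-6-(propan-2-yl)cyclohex-2-en-1-yl]-2-{[(4-methoxyphenyl)methoxy]methyl}prop-2-enoic acid | OC(=O)/C(=C/[C@@H]1C=C(CO)CC[C@H]1C(C)C)COCc2ccc(OC)cc2 | intermediate
27 | tert-butyl (5aS,6R,9S,9aS)-9-hydroxy-9-[({(2E)-3-[(1S,6S)-3-(hydroxymethyl)-6-(propan-2-yl)cyclohex-2-en-1-yl]-2-{[(4-methoxyphenyl)methoxy]methyl}prop-2-enoyl}oxy)methyl]-1-oxo-6-(propan-2-yl)-1,3,5a,6,7,8,9,9a-octahydro-2-benzoxepine-4-carboxylate | CC(C)[C@H]1CC[C@@](O)(COC(=O)/C(=C/[C@@H]3C=C(CO)CC[C@H]3C(C)C)COCc4ccc(OC)cc4)[C@H]2C(=O)OCC(C(=O)OC(C)(C)C)=C[C@H]12 | intermediate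
28 | (5aS,6R,9S,9aS)-9-hydroxy-9-[({(2E)-2-(hydroxymethyl)-3-[(1S,6S)-3-(hydroxymethyl)-6-(propan-2-yl)cyclohex-2-en-1-yl]prop-2-enoyl}oxy)methyl]-1-oxo-6-(propan-2-yl)-1,3,5a,6,7,8,9,9a-octahydro-2-benzoxepine-4-carboxylic acid | CC(C)[C@H]1CC[C@@](O)(COC(=O)/C(=C/[C@@H]2C=C(CO)CC[C@H]2C(C)C)CO)[C@H]2C(=O)OCC(C(=O)O)=C[C@H]12 | target

**Step count and risks**

Total step count: 12. Longest linear sequence: 8 steps (steps 5–12, from 1 and 2 through 14, 16, 18, 23, 24, 26 and 27 to 28).

The three steps most likely to fail: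

**Step 3 (the proposed new step).** The β-keto carboxylate 9 may lose CO2 or be deprotonated before the ylide adds, and facial selectivity at the ketone is not yet demonstrated on such a salt. The fallback uses only known chemistry, sets out from 6 and comes back at 11. Lanthanide-catalysed aqueous hydroxymethylation of the silyl enol ether (aq. HCHO, Yb(OTf)3, THF/H2O) gives (2R,3R,4R)-3-ethenyl-2-(hydroxymethyl)-4-(propan-2-yl)cyclohexan-1-one F1. Silylation (t-BuMe2SiCl, imidazole, DMF) gives (2R,3R,4R)-2-({[tert-butyl(dimethyl)silyl]oxy}methyl)-3-ethenyl-4-(propan-2-yl)cyclohexan-1-one F2, a ketone with no acidic β-dicarbonyl proton. Ordinary Corey–Chaykovsky epoxidation (Me3S+ I−, n-BuLi, THF, −10 → 0 °C, axial attack) gives tert-butyl{[(3S,4R,5R,6R)-5-ethenyl-6-(propan-2-yl)-1-oxaspiro[2.5]octan-4-yl]methoxy}dimethylsilane F3. Bu4NF in THF frees [(3S,4R,5R,6R)-5-ethenyl-6-(propan-2-yl)-1-oxaspiro[2.5]octan-4-yl]methanol F4. Dess–Martin oxidation (NaHCO3, CH2Cl2) gives (3S,4S,5R,6R)-5-ethenyl-6-(propan-2-yl)-1-oxaspiro[2.5]octane-4-carbaldehyde F5, and Pinnick oxidation (NaClO2, NaH2PO4, 2-methylbut-2-ene) gives (3S,4S,5R,6R)-5-ethenyl-6-(propan-2-yl)-1-oxaspiro[2.5]octane-4-carboxylic acid F6. O-Alkylation with 7 (Cs2CO3, DMF, 0 °C) then gives 11.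

**Step 8.** The olefination may give a poor E/Z ratio, and the basic carbanion may epimerise or conjugate the sensitive β,γ-unsaturated aldehyde 18. The fallback replaces ozonolysis/olefination by cross-metathesis; it sets out from 16 and comes back at 23. Etherification of commercial methyl 2-(bromomethyl)prop-2-enoate with 20 (NaH, THF, 0 °C) gives methyl 2-{[(4-methoxyphenyl)methoxy]methyl}prop-2-enoate F7. Cross-metathesis of F7 (excess) with the vinyl group of 16 (second-generation Hoveyda–Grubbs catalyst, CH2Cl2, 40 °C) gives 23 directly as the thermodynamically favoured E isomer, without ever forming an aldehyde.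

**Step 11.** Opening of the hindered 2,2-disubstituted epoxide may be slow, and the strained bicyclic allylic lactone 12 may not survive prolonged heating with carboxylate (ring opening at the allylic ester, epimerisation at C9a). The fallback reverses the order of union and ring closure; it sets out from 11 (with 26) and comes back at 27. Carboxylate opening of the epoxide of monocyclic 11 with 26 (Cs2CO3 cat., DMF, 50 °C) gives 2-(tert-butoxycarbonyl)prop-2-en-1-yl (1S,2S,5R,6R)-6-ethenyl-2-hydroxy-2-[({(2E)-3-[(1S,6S)-3-(hydroxymethyl)-6-(propan-2-yl)cyclohex-2-en-1-yl]-2-{[(4-methoxyphenyl)methoxy]methyl}prop-2-enoyl}oxy)methyl]-5-(propan-2-yl)cyclohexane-1-carboxylate F8. Ring-closing metathesis of F8 (second-generation Hoveyda–Grubbs catalyst, toluene, 80 °C) then closes ring B to give 27; the trisubstituted alkenes of the acyl half do not take part.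

**Further compounds**

F1 | step 3 | (2R,3R,4R)-3-ethenyl-2-(hydroxymethyl)-4-(propan-2-yl)cyclohexan-1-one | CC(C)[C@H]1CCC(=O)[C@@H](CO)[C@@H]1C=C
F2 | step 3 | (2R,3R,4R)-2-({[tert-butyl(dimethyl)silyl]oxy}methyl)-3-ethenyl-4-(propan-2-yl)cyclohexan-1-one | CC(C)[C@H]1CCC(=O)[C@@H](CO[Si](C)(C)C(C)(C)C)[C@@H]1C=C
F3 | step 3 | tert-butyl{[(3S,4R,5R,6R)-5-ethenyl-6-(propan-2-yl)-1-oxaspiro[2.5]octan-4-yl]methoxy}dimethylsilane | CC(C)[C@H]1CC[C@@]2(CO2)[C@@H](CO[Si](C)(C)C(C)(C)C)[C@@H]1C=C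
F4 | step 3 | [(3S,4R,5R,6R)-5-ethenyl-6-(propan-2-yl)-1-oxaspiro[2.5]octan-4-yl]methanol | CC(C)[C@H]1CC[C@@]2(CO2)[C@@H](CO)[C@@H]1C=C
F5 | step 3 | (3S,4S,5R,6R)-5-ethenyl-6-(propan-2-yl)-1-oxaspiro[2.5]octane-4-carbaldehyde | CC(C)[C@H]1CC[C@@]2(CO2)[C@@H](C=O)[C@@H]1C=C
F6 | step 3 | (3S,4S,5R,6R)-5-ethenyl-6-(propan-2-yl)-1-oxaspiro[2.5]octane-4-carboxylic acid | CC(C)[C@H]1CC[C@@]2(CO2)[C@@H](C(=O)O)[C@@H]1C=C
F7 | step 8 | methyl 2-{[(4-methoxyphenyl)methoxy]methyl}prop-2-enoate | COC(=O)C(=C)COCc1ccc(OC)cc1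
F8 | step 11 | 2-(tert-butoxycarbonyl)prop-2-en-1-yl (1S,2S,5R,6R)-6-ethenyl-2-hydroxy-2-[({(2E)-3-[(1S,6S)-3-(hydroxymethyl)-6-(propan-2-yl)cyclohex-2-en-1-yl]-2-{[(4-methoxyphenyl)methoxy]methyl}prop-2-enoyl}oxy)methyl]-5-(propan-2-yl)cyclohexane-1-carboxylate | CC(C)[C@H]1CC[C@@](O)(COC(=O)/C(=C/[C@@H]2C=C(CO)CC[C@H]2C(C)C)COCc2ccc(OC)cc2)[C@@H](C(=O)OCC(=C)C(=O)OC(C)(C)C)[C@@H]1C=C
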